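All runs are calculated for an exercise.

By the last reading of the earlier ash flask the target has taken 0.0275 M of the 0.050 M of coupling partner, yet it still gains 6.9 percentage points in 10.0 s, against 8.0% in the first 10.0 s. The gain shrinks less than the partner does, so I treat the target's rate as pseudo-first-order in [starting material].

| setting | ash | cedar | green | amber |
|---|---|---|---|---|
| starting material | 0.10 M | 0.10 M | 0.10 M | 0.10 M |
| coupling partner | 0.050 M | 0.075 M | 0.100 M | 0.100 M |
| initiator | 3.3 mM | 3.3 mM | 3.3 mM | 3.3 mM |
| temperature | 85 °C | 118 °C |  |  |
| remark | run made earlier | run made earlier | at 70 °C throughout | at 70 °C until 50 s, from then on at 130 °C |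
| time |  |  | 2.5 min | 2.5 min |

- ash (time / s: target / %, side product / %, starting material / %): 10.0: 8.0, 0, 90.3; 15.0: 11.4, 1.1, 89.3; 30.0: 20.6, 0, 78.7; 40.0: 27.5, 2.9, 72.1
- cedar (time / s: target / %, side product / %, starting material / %): 10.0: 39.4, 2.8, 57.0

(standard deviation of a reading: 1 percentage point)

- the flask that ends with the higher share of target in all that became target or side product, or "neither" when 2 percentage points or less lies between them (green / amber / neither)
- share of target in all that became target or side product, green
- share of target in all that became target or side product, amber

- a species is counted by the starting material in it: one side product counts as two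

The loss of starting material gives 0.00818 s⁻¹ in ash and 0.0562 s⁻¹ in cedar. Carrying that factor per degree along, I get 0.00340 s⁻¹ for green, hence a conversion of 40.0%. For amber's hot stretch I get 0.113 s⁻¹, and over 100 s that is ample, so I take amber's conversion as complete.

Side product counts as two, so I let it form from starting material plus target. [starting material] then cancels against the target's rate, and side product over target grows in step with [target]. That gives my carried quantity, the side ratio σ: side product over target, divided by [target]. Cedar reads 1.80 L mol⁻¹, ash 3.83 L mol⁻¹.

This is the weak link, since each reading of side product is a few points with a scatter of 1 point. So I pool the two readings: 2.47 L mol⁻¹. If x is the target fraction, x plus σ times the charged [starting material] times x squared equals the conversion. Amber then gives 83.0% and green 91.7%, so I commit to green, higher than amber.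

The forecast says green, with 96% and 93%, each above mine, and it puts amber lower in these words: “Amber gets hotter and ends partner-starved, so it should be somewhat worse”. The flask gives green, with 95.2% and 82.9%.

    initiator → 2 initiating radical (k = 1.10 × 10⁻⁴ s⁻¹, Ea = 113 kJ mol⁻¹)
    starting material + initiating radical → capped initiator + first chain carrier (k = 1.80 × 10⁵ L mol⁻¹ s⁻¹, Ea = 22.0 kJ mol⁻¹)
    coupling partner + first chain carrier → target + second chain carrier (k = 22000 L mol⁻¹ s⁻¹, Ea = 24.0 kJ mol⁻¹)
    starting material + second chain carrier → by-product + first chain carrier (k = 22000 L mol⁻¹ s⁻¹, Ea = 8.00 kJ mol⁻¹)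
    2 first chain carrier → ended chains A (k = 2.00 × 10⁶ L mol⁻¹ s⁻¹, Ea = 20.0 kJ mol⁻¹)
    2 second chain carrier → ended chains B (k = 7.00 × 10⁶ L mol⁻¹ s⁻¹, Ea = 11.0 kJ mol⁻¹)
    starting material + target → side product (k = 0.00460 L mol⁻¹ s⁻¹, Ea = 73.0 kJ mol⁻¹)
    (constants at 70 °C)

At the end amber's σ stands at 2.49 L mol⁻¹ and green's at 1.08 L mol⁻¹, against my 2.47 L mol⁻¹. A neighbouring flask is amber with 0.0020 M of initiator. I multiply σ by the root of the ratio of initiator charges, which gives 3.17 L mol⁻¹, and the same equation at full conversion gives 79.8%. That flask leaves 0.24% of its starting material and ends at 76.8%.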